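**Retrosynthetic overview**
1. Target 21 ← desilylation and C8 tigloylation of the macrocyclic C8 carbinol 19.
2. Ten-membered ring ← C7–C8 bond: intramolecular Ni/Cr addition of the butenolide C7 alkenyl metal (a β-acylvinyl anion) to the C8 aldehyde of 17.
3. Bromobutenolide 9 ← C6–C7 bond plus lactonisation: the magnesium carbenoid of gem-dibromoacrylate 3 (a geminal β-acylvinyl dianion linchpin for C7) adds to epoxy aldehyde 6.
4. C1/C10 ← Brown anti-crotylation of the C1 aldehyde from ozonolysis; C4/C5 ← Sharpless epoxidation of nerol.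
5. Ring order: oxirane (step 3), butenolide (step 5), ten-membered carbocycle (step 11).

Locants follow germacrane numbering (ring C1–C10; C11, C12, C13 = butenolide α-carbon, lactone carbonyl, acetoxymethyl carbon; C14 = 10-methyl; C15 = 4-methyl). The target is read as (1S,4R,5S,6S,8S,10R) with a cis-oxirane and an E (tiglate) ester.

**Step 1**
Reactants: 1 ethyl bromopyruvate
Product: 2 ethyl 3-acetoxy-2-oxopropanoate
Conditions: KOAc, AcOH (cat.), acetone, 0 °C to rt
Reagents that add atoms: potassium acetate, CC(=O)[O-].[K+]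
Why: SN2 displacement of the activated α-bromo ketone by acetate (carboxylate alkylation) installs the future C13 acetoxy group at the start; no stereocentre.

**Step 2**
Reactants: 2 ethyl 3-acetoxy-2-oxopropanoate
Product: 3 ethyl 2-(acetoxymethyl)-3,3-dibromoacrylate
Conditions: CBr4, PPh3, CH2Cl2, 0 °C
Reagents that add atoms: carbon tetrabromide, BrC(Br)(Br)Br
Why: Ramirez dibromomethylenation (Wittig reaction of Ph3P=CBr2) of the electrophilic α-keto ester carbonyl gives the gem-dibromoalkene whose CBr2 carbon becomes C7; no stereocentre.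

**Step 3**
Reactants: 4 nerol
Product: 5 (2S,3R)-2,3-epoxynerol
Conditions: Ti(OiPr)4 (10 mol %), L-(+)-diethyl tartrate (12 mol %), t-BuOOH, 4 Å MS, CH2Cl2, −20 °C
Reagents that add atoms: tert-butyl hydroperoxide, CC(C)(C)OO
Why: Sharpless asymmetric epoxidation of the Z allylic alcohol; the L-(+)-tartrate catalyst delivers oxygen to the face that gives the (2S,3R) cis-oxirane, which sets C5 (S) and C4 (R), and the remote trisubstituted alkene is untouched.

**Step 4**
Reactants: 5 (2S,3R)-2,3-epoxynerol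
Product: 6 (2R,3R)-3-methyl-3-(4-methylpent-3-en-1-yl)oxirane-2-carbaldehyde
Conditions: TEMPO (10 mol %), PhI(OAc)2, CH2Cl2, rt
Reagents that add atoms: none
Why: Oxoammonium (TEMPO) oxidation stops at the aldehyde and leaves the epoxide intact; the oxirane α-carbon does not enolise, so C5 is retained (the descriptor changes only through CIP priority).

**Step 5**
Reactants: 3 ethyl 2-(acetoxymethyl)-3,3-dibromoacrylate; 6 (2R,3R)-3-methyl-3-(4-methylpent-3-en-1-yl)oxirane-2-carbaldehyde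
Product: 9 [(5R)-4-bromo-5-[(2S,3R)-3-methyl-3-(4-methylpent-3-en-1-yl)oxiran-2-yl]-2-oxo-2,5-dihydrofuran-3-yl]methyl acetate, via magnesium carbenoid 7 (not isolated), via magnesium alkoxide adduct 8 (not isolated)
Conditions: 3, i-PrMgCl, Et2O, −78 °C; then 6, −78 to −20 °C; aq NH4Cl
Reagents that add atoms: none
Why: Bromine–magnesium exchange on a β,β-dibromoacrylate (a known reaction type) occurs at the bromine cis to the ester by chelation and gives a configurationally stable magnesium alkylidene carbenoid, a β-acylvinyl anion (homoenolate-type d3) equivalent; its C7 (normally the electrophilic β-carbon of an acrylate) adds to the electrophilic aldehyde carbon C6 under Felkin–Anh/Cornforth control (attack anti to the oxirane C–O bond, past H), which sets C6 anti to the epoxide oxygen, and the cis γ-alkoxide then lactonises onto the ethyl ester.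

**Step 6**
Reactants: 9 [(5R)-4-bromo-5-[(2S,3R)-3-methyl-3-(4-methylpent-3-en-1-yl)oxiran-2-yl]-2-oxo-2,5-dihydrofuran-3-yl]methyl acetate
Product: 11 [(5R)-4-bromo-5-[(2S,3R)-3-methyl-3-(3-oxopropyl)oxiran-2-yl]-2-oxo-2,5-dihydrofuran-3-yl]methyl acetate, via secondary ozonide 10 (not isolated)
Conditions: O3, CH2Cl2, −78 °C (stopped when 9 is consumed); then Me2S, −78 °C to rt
Reagents that add atoms: ozone, [O-][O+]=O
Why: Ozonolysis with reductive work-up cleaves only the electron-rich trisubstituted alkene (the bromobutenolide alkene is tetrasubstituted and electron-poor) and unveils the C1 aldehyde; no stereocentre is touched.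

**Step 7**
Reactants: 11 [(5R)-4-bromo-5-[(2S,3R)-3-methyl-3-(3-oxopropyl)oxiran-2-yl]-2-oxo-2,5-dihydrofuran-3-yl]methyl acetate
Product: 13 [(5R)-4-bromo-5-[(2S,3R)-3-[(3S,4R)-3-hydroxy-4-methylhex-5-en-1-yl]-3-methyloxiran-2-yl]-2-oxo-2,5-dihydrofuran-3-yl]methyl acetate, via borinate ester 12 (not isolated)
Conditions: (E)-crotyl-B(Ipc)2 [Ipc from (−)-α-pinene, i.e. the reagent made from (+)-Ipc2BOMe], THF–Et2O, −78 °C; then pH 7 phosphate buffer, 30 % H2O2, MeOH, 0 °C
Reagents that add atoms: B-[(E)-but-2-en-1-yl]diisopinocampheylborane, C/C=C/CB([C@H]1C[C@H]2C[C@@H]([C@@H]1C)C2(C)C)[C@H]1C[C@H]2C[C@@H]([C@@H]1C)C2(C)C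
Why: Brown crotylboration through a chair Zimmerman–Traxler transition state: the E-crotyl unit gives the anti (OH/Me) pair and this antipode of the reagent adds to the aldehyde Re face under reagent control, which sets C1 (S) and C10 (R) and turns the minor enantiomer from step 3 into a separable diastereomer.

**Step 8**
Reactants: 13 [(5R)-4-bromo-5-[(2S,3R)-3-[(3S,4R)-3-hydroxy-4-methylhex-5-en-1-yl]-3-methyloxiran-2-yl]-2-oxo-2,5-dihydrofuran-3-yl]methyl acetate
Product: 14 [(5R)-4-bromo-5-[(2S,3R)-3-methyl-3-[(3S,4R)-4-methyl-3-(triethylsilyloxy)hex-5-en-1-yl]oxiran-2-yl]-2-oxo-2,5-dihydrofuran-3-yl]methyl acetate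
Conditions: TESCl, imidazole, DMF, 0 °C
Reagents that add atoms: chlorotriethylsilane, CC[Si](Cl)(CC)CC
Why: Silyl ether formation under non-acidic conditions masks the C1 hydroxyl, which would otherwise open the 4,5-epoxide (5-exo) or form a lactol with the later C8 aldehyde; no stereocentre is touched.

**Step 9**
Reactants: 14 [(5R)-4-bromo-5-[(2S,3R)-3-methyl-3-[(3S,4R)-4-methyl-3-(triethylsilyloxy)hex-5-en-1-yl]oxiran-2-yl]-2-oxo-2,5-dihydrofuran-3-yl]methyl acetate
Product: 16 [(5R)-4-bromo-5-[(2S,3R)-3-[(3S,4R)-6-hydroxy-4-methyl-3-(triethylsilyloxy)hexyl]-3-methyloxiran-2-yl]-2-oxo-2,5-dihydrofuran-3-yl]methyl acetate, via B-alkyl-9-borabicyclononane 15 (not isolated)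
Conditions: 9-BBN, THF, 0 °C to rt; then pH 7 phosphate buffer, 30 % H2O2, 0 °C to rt
Reagents that add atoms: hydrogen peroxide, OO
Why: Anti-Markovnikov hydroboration–oxidation; 9-BBN reacts only with the terminal alkene and places boron at C8, and the buffered oxidation spares the acetate and the bromobutenolide; no new stereocentre.

**Step 10**
Reactants: 16 [(5R)-4-bromo-5-[(2S,3R)-3-[(3S,4R)-6-hydroxy-4-methyl-3-(triethylsilyloxy)hexyl]-3-methyloxiran-2-yl]-2-oxo-2,5-dihydrofuran-3-yl]methyl acetate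
Product: 17 [(5R)-4-bromo-5-[(2S,3R)-3-methyl-3-[(3S,4R)-4-methyl-6-oxo-3-(triethylsilyloxy)hexyl]oxiran-2-yl]-2-oxo-2,5-dihydrofuran-3-yl]methyl acetate
Conditions: TEMPO (10 mol %), PhI(OAc)2, CH2Cl2, rt
Reagents that add atoms: none
Why: TEMPO oxidation of the primary alcohol gives the C8 aldehyde without over-oxidation; C10 is β to the carbonyl and cannot epimerise.

**Step 11**
Reactants: 17 [(5R)-4-bromo-5-[(2S,3R)-3-methyl-3-[(3S,4R)-4-methyl-6-oxo-3-(triethylsilyloxy)hexyl]oxiran-2-yl]-2-oxo-2,5-dihydrofuran-3-yl]methyl acetate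
Product: 19 (1S,4R,5S,6S,8S,10R)-13-acetoxy-4,5-epoxy-8-hydroxy-1-(triethylsilyloxy)germacr-7(11)-en-12,6-olide, via alkenylchromium dichloride 18 (not isolated)
Conditions: CrCl2 (10 equiv), NiCl2 (0.2 equiv), degassed DMSO, rt, syringe-pump addition of 17 to a final 2 mM; aqueous work-up
Reagents that add atoms: none
Why: Nozaki–Hiyama–Kishi ring closure: zerovalent nickel inserts into the activated C7–Br bond and transmetalates to trivalent chromium, and the alkenylchromium again acts as a β-acylvinyl anion (d3 umpolung; C7 is the normally electrophilic β-carbon of the unsaturated lactone) that adds to the electrophilic C8 aldehyde to close the ten-membered ring; C8 (S) is expected from Re-face addition in a transition state that holds the chromium-bound oxygen in the butenolide plane beside the C13 acetoxymethyl group while the C9–C1 tether bridges the face that already carries C5, which is a conformational prediction and not reagent control.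

**Step 12**
Reactants: 19 (1S,4R,5S,6S,8S,10R)-13-acetoxy-4,5-epoxy-8-hydroxy-1-(triethylsilyloxy)germacr-7(11)-en-12,6-olide
Product: 20 (1S,4R,5S,6S,8S,10R)-13-acetoxy-4,5-epoxy-8-[(E)-2-methylbut-2-enoyloxy]-1-(triethylsilyloxy)germacr-7(11)-en-12,6-olide
Conditions: tigloyl chloride, pyridine, DMAP (cat.), CH2Cl2, 0 °C to rt
Reagents that add atoms: tigloyl chloride, C/C=C(\C)C(Cl)=O
Why: DMAP-catalysed O-acylation with retention at C8; the E (tiglate) geometry is the thermodynamically stable one, and pyridine is used instead of a trialkylamine to avoid deconjugation through a vinylketene.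

**Step 13**
Reactants: 20 (1S,4R,5S,6S,8S,10R)-13-acetoxy-4,5-epoxy-8-[(E)-2-methylbut-2-enoyloxy]-1-(triethylsilyloxy)germacr-7(11)-en-12,6-olide
Product: 21 (1S,4R,5S,6S,8S,10R)-13-acetoxy-4,5-epoxy-1-hydroxy-8-[(E)-2-methylbut-2-enoyloxy]germacr-7(11)-en-12,6-olide (target)
Conditions: HF·pyridine, excess pyridine, THF, 0 °C
Reagents that add atoms: none
Why: Pyridine-buffered fluoride desilylation frees the C1 hydroxyl without opening the trisubstituted epoxide (transannular attack is acid-promoted) and without touching the tiglate, acetate or butenolide; no stereocentre is affected.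

**Compound list**
1 | ethyl bromopyruvate | CCOC(=O)C(=O)CBr | starting material
2 | ethyl 3-acetoxy-2-oxopropanoate | CCOC(=O)C(=O)COC(C)=O | intermediate
3 | ethyl 2-(acetoxymethyl)-3,3-dibromoacrylate | CCOC(=O)C(COC(C)=O)=C(Br)Br | intermediate
4 | nerol, (Z)-3,7-dimethylocta-2,6-dien-1-ol | CC(C)=CCC/C(C)=C\CO | starting material
5 | (2S,3R)-2,3-epoxynerol | CC(C)=CCC[C@@]1(C)O[C@H]1CO | intermediate
6 | (2R,3R)-3-methyl-3-(4-methylpent-3-en-1-yl)oxirane-2-carbaldehyde | CC(C)=CCC[C@@]1(C)O[C@H]1C=O | intermediate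
7 | ethyl (E)-2-(acetoxymethyl)-3-bromo-3-(chloromagnesio)acrylate, Mg cis to the ester | CCOC(=O)/C(COC(C)=O)=C(/Br)[Mg]Cl | intermediate (not isolated)
8 | chloromagnesium alkoxide of ethyl (2E,4R)-2-(acetoxymethyl)-3-bromo-4-hydroxy-4-[(2S,3R)-3-methyl-3-(4-methylpent-3-en-1-yl)oxiran-2-yl]but-2-enoate | CC(C)=CCC[C@@]1(C)O[C@H]1[C@@H](O[Mg]Cl)/C(Br)=C(/COC(C)=O)C(=O)OCC | intermediate (not isolated)
9 | [(5R)-4-bromo-5-[(2S,3R)-3-methyl-3-(4-methylpent-3-en-1-yl)oxiran-2-yl]-2-oxo-2,5-dihydrofuran-3-yl]methyl acetate | CC(C)=CCC[C@@]1(C)O[C@H]1[C@H]1OC(=O)C(COC(C)=O)=C1Br | intermediate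
10 | secondary ozonide of 9, 5,5-dimethyl-1,2,4-trioxolan-3-yl in place of the alkene (ozonide CH unassigned) | CC1(C)OOC(CC[C@@]2(C)O[C@H]2[C@H]2OC(=O)C(COC(C)=O)=C2Br)O1 | intermediate (not isolated)
11 | [(5R)-4-bromo-5-[(2S,3R)-3-methyl-3-(3-oxopropyl)oxiran-2-yl]-2-oxo-2,5-dihydrofuran-3-yl]methyl acetate | O=CCC[C@@]1(C)O[C@H]1[C@H]1OC(=O)C(COC(C)=O)=C1Br | intermediate
12 | diisopinocampheylborinate ester of 13 | C=C[C@@H](C)[C@@H](OB([C@H]1C[C@H]2C[C@@H]([C@@H]1C)C2(C)C)[C@H]1C[C@H]2C[C@@H]([C@@H]1C)C2(C)C)CC[C@@]1(C)O[C@H]1[C@H]1OC(=O)C(COC(C)=O)=C1Br | intermediate (not isolated)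
13 | [(5R)-4-bromo-5-[(2S,3R)-3-[(3S,4R)-3-hydroxy-4-methylhex-5-en-1-yl]-3-methyloxiran-2-yl]-2-oxo-2,5-dihydrofuran-3-yl]methyl acetate | C=C[C@@H](C)[C@@H](O)CC[C@@]1(C)O[C@H]1[C@H]1OC(=O)C(COC(C)=O)=C1Br | intermediate
14 | triethylsilyl ether of 13 at the (3S) hydroxyl | C=C[C@@H](C)[C@@H](O[Si](CC)(CC)CC)CC[C@@]1(C)O[C@H]1[C@H]1OC(=O)C(COC(C)=O)=C1Br | intermediate
15 | B-alkyl-9-borabicyclo[3.3.1]nonane from 14, boron on the terminal carbon (C8) | C(C[C@@H](C)[C@@H](O[Si](CC)(CC)CC)CC[C@@]1(C)O[C@H]1[C@H]1OC(=O)C(COC(C)=O)=C1Br)B1C2CCCC1CCC2 | intermediate (not isolated)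
16 | [(5R)-4-bromo-5-[(2S,3R)-3-[(3S,4R)-6-hydroxy-4-methyl-3-(triethylsilyloxy)hexyl]-3-methyloxiran-2-yl]-2-oxo-2,5-dihydrofuran-3-yl]methyl acetate | OCC[C@@H](C)[C@@H](O[Si](CC)(CC)CC)CC[C@@]1(C)O[C@H]1[C@H]1OC(=O)C(COC(C)=O)=C1Br | intermediate
17 | [(5R)-4-bromo-5-[(2S,3R)-3-methyl-3-[(3S,4R)-4-methyl-6-oxo-3-(triethylsilyloxy)hexyl]oxiran-2-yl]-2-oxo-2,5-dihydrofuran-3-yl]methyl acetate | O=CC[C@@H](C)[C@@H](O[Si](CC)(CC)CC)CC[C@@]1(C)O[C@H]1[C@H]1OC(=O)C(COC(C)=O)=C1Br | intermediate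
18 | alkenylchromium dichloride from 17, CrCl2 in place of Br at C7 | O=CC[C@@H](C)[C@@H](O[Si](CC)(CC)CC)CC[C@@]1(C)O[C@H]1[C@H]1OC(=O)C(COC(C)=O)=C1[Cr](Cl)Cl | intermediate (not isolated)
19 | (1S,4R,5S,6S,8S,10R)-13-acetoxy-4,5-epoxy-8-hydroxy-1-(triethylsilyloxy)germacr-7(11)-en-12,6-olide | O[C@H]1C[C@@H](C)[C@@H](O[Si](CC)(CC)CC)CC[C@@]2(C)O[C@H]2[C@H]2OC(=O)C(COC(C)=O)=C12 | intermediate
20 | (1S,4R,5S,6S,8S,10R)-13-acetoxy-4,5-epoxy-8-[(E)-2-methylbut-2-enoyloxy]-1-(triethylsilyloxy)germacr-7(11)-en-12,6-olide | C/C=C(\C)C(=O)O[C@H]1C[C@@H](C)[C@@H](O[Si](CC)(CC)CC)CC[C@@]2(C)O[C@H]2[C@H]2OC(=O)C(COC(C)=O)=C12 | intermediate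
21 | (1S,4R,5S,6S,8S,10R)-13-acetoxy-4,5-epoxy-1-hydroxy-8-[(E)-2-methylbut-2-enoyloxy]germacr-7(11)-en-12,6-olide, CNP0159184.1 | C/C=C(\C)C(=O)O[C@H]1C[C@@H](C)[C@@H](O)CC[C@@]2(C)O[C@H]2[C@H]2OC(=O)C(COC(C)=O)=C12 | target

**Step count and risks**
Total: 13 steps. Longest linear sequence: 11 steps (nerol 4 to 21, steps 3–13); steps 1–2 make the linchpin 3 in a side branch.

Most likely to fail:

1. Step 11 (Ni/Cr ring closure). The C8 configuration rests on a conformational prediction, and the C7 alkenyl metal has the lactone oxygen in a β position. The fallback sets out from 17 and rejoins the route at 20. If the closure gives mainly the C8 epimer, (1S,4R,5S,6S,8R,10R)-13-acetoxy-4,5-epoxy-8-hydroxy-1-(triethylsilyloxy)germacr-7(11)-en-12,6-olide F1, this alcohol is not acylated with retention. It is instead esterified with inversion by a Mitsunobu reaction (tiglic acid, PPh3, DIAD, toluene, 0 °C), an SN2 displacement at C8 that delivers 20 directly; SN2′ attack is disfavoured because C11 is fully substituted. Either C8 epimer from the ring closure therefore reaches 20 in one step.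

2. Step 5 (magnesium carbenoid addition). The allylic acetate of 3 may compete with the ester as chelating group during the exchange, or be attacked by the Grignard reagent. The fallback sets out from 3 (with 6) and rejoins at 9.
   - The acetate is removed by acid-catalysed ethanolysis (cat. HCl, EtOH) to give ethyl 3,3-dibromo-2-(hydroxymethyl)acrylate F2.
   - Silylation (TBSCl, imidazole, DMF) gives ethyl 3,3-dibromo-2-[(tert-butyldimethylsilyloxy)methyl]acrylate F3.
   - With i-PrMgCl (Et2O, −78 °C) the ester is now the only chelating group and the exchange gives the silyloxy magnesium carbenoid F4 (not isolated).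
   - F4 adds to 6 to give the magnesium alkoxide adduct F5 (not isolated), which lactonises to the silyloxymethyl bromobutenolide F6.
   - HF·pyridine/pyridine gives the hydroxymethyl bromobutenolide F7, and Ac2O/pyridine returns 9.

3. Step 9 (hydroboration–oxidation). The peroxide work-up may attack the bromobutenolide (a vinylogous acyl bromide) or the acetate. The fallback sets out from 14 and rejoins at 17, bypassing 15 and 16 and making step 10 unnecessary. It is an aldehyde-selective (anti-Markovnikov) Wacker oxidation of the terminal alkene: PdCl2(PhCN)2 (10 mol %), CuCl2 (10 mol %), AgNO2 (5 mol %), O2 (1 atm), t-BuOH/MeNO2, rt. It uses no boron and no peroxide, and the divalent palladium does not insert into the alkenyl bromide.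

**Further compounds**
F1 | step 11 | (1S,4R,5S,6S,8R,10R)-13-acetoxy-4,5-epoxy-8-hydroxy-1-(triethylsilyloxy)germacr-7(11)-en-12,6-olide | O[C@@H]1C[C@@H](C)[C@@H](O[Si](CC)(CC)CC)CC[C@@]2(C)O[C@H]2[C@H]2OC(=O)C(COC(C)=O)=C12
F2 | step 5 | ethyl 3,3-dibromo-2-(hydroxymethyl)acrylate | CCOC(=O)C(CO)=C(Br)Br
F3 | step 5 | ethyl 3,3-dibromo-2-[(tert-butyldimethylsilyloxy)methyl]acrylate | CCOC(=O)C(CO[Si](C)(C)C(C)(C)C)=C(Br)Br
F4 | step 5 | ethyl (E)-3-bromo-2-[(tert-butyldimethylsilyloxy)methyl]-3-(chloromagnesio)acrylate (not isolated) | CCOC(=O)/C(CO[Si](C)(C)C(C)(C)C)=C(/Br)[Mg]Cl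
F5 | step 5 | chloromagnesium alkoxide of ethyl (2E,4R)-3-bromo-2-[(tert-butyldimethylsilyloxy)methyl]-4-hydroxy-4-[(2S,3R)-3-methyl-3-(4-methylpent-3-en-1-yl)oxiran-2-yl]but-2-enoate (not isolated) | CC(C)=CCC[C@@]1(C)O[C@H]1[C@@H](O[Mg]Cl)/C(Br)=C(/CO[Si](C)(C)C(C)(C)C)C(=O)OCC
F6 | step 5 | (5R)-4-bromo-3-[(tert-butyldimethylsilyloxy)methyl]-5-[(2S,3R)-3-methyl-3-(4-methylpent-3-en-1-yl)oxiran-2-yl]furan-2(5H)-one | CC(C)=CCC[C@@]1(C)O[C@H]1[C@H]1OC(=O)C(CO[Si](C)(C)C(C)(C)C)=C1Br
F7 | step 5 | (5R)-4-bromo-3-(hydroxymethyl)-5-[(2S,3R)-3-methyl-3-(4-methylpent-3-en-1-yl)oxiran-2-yl]furan-2(5H)-one | CC(C)=CCC[C@@]1(C)O[C@H]1[C@H]1OC(=O)C(CO)=C1Br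
F0 | step 9 | none | none
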